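Read the pace first.

| setting | Sunday's | Thursday's | spring | winter | dusk |
|---|---|---|---|---|---|
| left-handed substrate | 20 mM | 20 mM | 20 mM | 20 mM | 20 mM |
| right-handed substrate | 20 mM | 20 mM | 20 mM | 20 mM | 20 mM |
| reagent | 25 mM | 120 mM | 20.0 mM | 40.0 mM | 80.0 mM |
| free catalyst | 0.40 mM | 0.40 mM | 0.40 mM | 0.40 mM | 0.40 mM |
| remark | run made earlier | run made earlier |  |  |  |
| time |  |  | 5.0 h | 5.0 h | 5.0 h |

| run | time / h | left-handed substrate / % | left-handed product / % | right-handed substrate / % | right-handed product / % |
|---|---|---|---|---|---|
| Sunday's | 0.667 | 43.4 | 3.1 | 48.6 | 3.1 |
| Sunday's | 1.33 | 41.0 | 7.2 | 46.8 | 3.7 |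
| Sunday's | 2.00 | 39.2 | 9.3 | 46.7 | 4.9 |
| Sunday's | 3.00 | 35.7 | 15.1 | 44.9 | 4.7 |
| Sunday's | 4.00 | 36.0 | 17.8 | 43.4 | 4.8 |
| Thursday's | 0.333 | 39.0 | 10.5 | 45.6 | 2.8 |
| Thursday's | 0.833 | 28.3 | 22.0 | 39.9 | 4.6 |
| Thursday's | 1.50 | 19.2 | 32.4 | 37.1 | 12.8 |
| Thursday's | 2.50 | 9.0 | 41.9 | 30.4 | 21.0 |
| Thursday's | 4.00 | 3.9 | 45.9 | 23.0 | 25.8 |

(scatter of a reading: 1 percentage point)

- free catalyst is single-handed; left-handed substrate and right-handed substrate are mirror images of each other, charged as a racemate, each of them at the stated concentration
- what was read earlier has a scatter of 1 percentage point, one standard deviation
- what may be going on: reagent + catalyst intermediate B -> free catalyst + right-handed product; left-handed substrate <-> right-handed substrate; free catalyst -> spent catalyst; free catalyst <-> dormant form; free catalyst + left-handed substrate <-> catalyst intermediate A; free catalyst + right-handed substrate <-> catalyst intermediate B; reagent + catalyst intermediate A -> free catalyst + left-handed product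

1. which of these there is most of at the end, counted by the substrate in it, spring (right-handed product / left-handed substrate / left-handed product / right-handed substrate)
2. which of these there is most of at the end, counted by the substrate in it, winter (right-handed product / left-handed substrate / left-handed product / right-handed substrate)
3. which of these there is most of at the end, counted by the substrate in it, dusk (right-handed product / left-handed substrate / left-handed product / right-handed substrate)
4. amount of the one of these that there is most of at the end, in percent of the left-handed substrate and right-handed substrate together charged, spring
5. amount of the one of these that there is most of at the end, in percent of the left-handed substrate and right-handed substrate together charged, winter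
6. amount of the one of these that there is most of at the end, in percent of the left-handed substrate and right-handed substrate together charged, dusk

I defined the pace p as the share of a substrate consumed per hour, and took it as proportional to the reagent present. Thursday's run, taken at its mean reagent up to 2.50 h and scaled to dusk's charge, read as a pace averaged over those hours of 0.511 h⁻¹ for left-handed substrate and 0.148 h⁻¹ for right-handed substrate. I used these as dusk's starting paces. Their ratio, the selectivity factor, read 3.45.

I looked for two things that could slow that pace. The first was the reagent, which I reckoned round by round for dusk. Reckoned with unslowed paces over 5.0 h, the mean reagent came to 0.819 of the charge. Putting that back gave smaller paces in the reckoning, and the mean rose to 0.834. This is the slowing factor f, a flask's mean reagent over its reagent charge, and it lies below one.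

The second was the catalyst, which I only suspected. Sunday's run at 3.00 h read 0.836 of Thursday's left-handed pace for equal reagent. That reading carries its scatter, so I held it aside as a possible further factor.

With f alone, I expected dusk to end at 44.1% left-handed product and 27.0% right-handed substrate. With that possible factor as well, I expected 41.6% and 29.8%, so I expected the left-handed product to stand above the right-handed substrate in dusk either way.

The forecast named right-handed substrate at 45% for spring, right-handed substrate at 39.5% for winter and left-handed product at 43% for dusk, on this ground: “The runs read as two parallel resolutions, each roughly first order in reagent and in its own substrate.”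

The flasks gave right-handed substrate at 43.8% in spring, right-handed substrate at 38.1% in winter and left-handed product at 43.2% in dusk, so the forecast was right on every count.

    reagent + catalyst intermediate B → free catalyst + right-handed product (k = 300 M⁻¹ h⁻¹)
    left-handed substrate ⇌ right-handed substrate (k = 0.0147 h⁻¹)
    free catalyst → spent catalyst (k = 0.111 h⁻¹)
    free catalyst ⇌ dormant form (K = 2.00, k = 0.130 h⁻¹)
    free catalyst + left-handed substrate ⇌ catalyst intermediate A (K = 50.0 M⁻¹, k = 1.08 × 10⁵ M⁻¹ h⁻¹)
    free catalyst + right-handed substrate ⇌ catalyst intermediate B (K = 43.0 M⁻¹, k = 5420 M⁻¹ h⁻¹)
    reagent + catalyst intermediate A → free catalyst + left-handed product (k = 790 M⁻¹ h⁻¹)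

Dusk kept 68% of its reagent, so the plain mean of start and end puts f near 0.840, close to my 0.834. The reagent charge accounts for the gap in right-handed substrate between dusk and spring: dusk holds 27.6%, and without the difference in reagent it holds 43.8%. Winter kept 61% of its reagent, so the same plain mean puts f there near 0.805. Thursday's pace, scaled to winter's charge, then gives 37.1% right-handed substrate, and winter held 38.1%.

The runs were computed for an exercise; noise was put on by code.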